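**Retrosynthetic overview**
- C40 = C14 ring B aldehyde + symmetrical C12 bis-phosphonate + C14 ring A aldehyde; the C10=C11 and C10'=C11' double bonds are made by two successive Horner–Wadsworth–Emmons (HWE) reactions, then the silyl ether is removed.
- Key C–C bonds: the ring–chain junctions C6–C7 and C6'–C7' are each made by intermolecular aldol addition of an acetate ester lithium enolate (ethyl acetate for ring B, tert-butyl acetate for ring A) to a hindered ring ketone, followed by E1cB loss of acetate to give the exocyclic "retro" alkene.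
- Each ring–CH–CHO unit is extended to the C14 aldehyde with Ph3P=C(Me)CHO; the C12 unit comes from a glyoxal equivalent and two C5 phosphonates.
- Stereocentre: yeast reduction of ketoisophorone, then LiBH(s-Bu)3, gives (4R,6R)-actinol; dehydrogenation gives the (4S)-silyloxy enone, which is C3 (S) of the target.
- Rings: neither ring is constructed. Ring B is carried intact from ketoisophorone and ring A from 2,6-dimethylphenol (dearomatising C-methylation).

Assumption: in the yeast step the cells, their cofactors and the sucrose feed are treated as the catalyst system, so that step has no spent-reagent entry.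

**Ring B: C14 aldehyde**

Step 1
Reactants: 1 2,6,6-trimethylcyclohex-2-ene-1,4-dione (ketoisophorone)
Product: 2 (6R)-2,2,6-trimethylcyclohexane-1,4-dione
Conditions: baker's yeast (Saccharomyces cerevisiae), sucrose, H2O, 30 °C
Reagents that add atoms: none
Why: Biocatalytic asymmetric conjugate (ene-reductase) reduction of the electron-poor ring C=C; the enzyme protonates C6 from one face and gives the (6R) dione in high ee.

Step 2
Reactants: 2 (6R)-2,2,6-trimethylcyclohexane-1,4-dione
Product: 3 (4R,6R)-4-hydroxy-2,2,6-trimethylcyclohexan-1-one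
Conditions: LiBH(s-Bu)3 (L-Selectride), THF, −78 °C; then NaOH, H2O2
Reagents that add atoms: none
Why: Substrate-controlled ketone reduction: the bulky hydride touches only the unhindered C4 carbonyl and attacks from the equatorial side (the axial side is blocked by the axial 2-methyl), giving the axial alcohol trans to the 6-methyl, which is (4R).

Step 3
Reactants: 3 (4R,6R)-4-hydroxy-2,2,6-trimethylcyclohexan-1-one
Product: 4 (4R,6R)-4-[(tert-butyldimethylsilyl)oxy]-2,2,6-trimethylcyclohexan-1-one
Conditions: t-BuMe2SiCl, imidazole, DMF, 40 °C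
Reagents that add atoms: tert-butyldimethylsilyl chloride, CC(C)(C)[Si](C)(C)Cl
Why: Imidazole-catalysed silylation of the secondary alcohol; the silyl ether survives every later base, hydride and oxidant and leaves both stereocentres untouched.

Step 4
Reactants: 4 (4R,6R)-4-[(tert-butyldimethylsilyl)oxy]-2,2,6-trimethylcyclohexan-1-one
Product: 6 tert-butyl(dimethyl){[(1R)-3,5,5-trimethyl-4-[(trimethylsilyl)oxy]cyclohex-3-en-1-yl]oxy}silane, via lithium enolate of the silyloxy ketone 5 (not isolated)
Conditions: LiN(i-Pr)2, THF, −78 → 0 °C; then Me3SiCl, Et3N, −78 °C → rt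
Reagents that add atoms: chlorotrimethylsilane, C[Si](C)(C)Cl
Why: Silyl enol ether formation; the ketone can enolise only toward C6, so one regioisomer forms, and the C6 stereocentre is erased on purpose while the carbinol centre is untouched.

Step 5
Reactants: 6 tert-butyl(dimethyl){[(1R)-3,5,5-trimethyl-4-[(trimethylsilyl)oxy]cyclohex-3-en-1-yl]oxy}silane
Product: 7 (4S)-4-[(tert-butyldimethylsilyl)oxy]-2,6,6-trimethylcyclohex-2-en-1-one
Conditions: Pd(OAc)2, MeCN, rt
Reagents that add atoms: none
Why: Saegusa–Ito oxidation: the palladium enolate undergoes β-hydride elimination into the ring to give the conjugated enone; the carbinol centre is unchanged in space and becomes (4S) only through the priority change.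

Step 6
Reactants: 7 (4S)-4-[(tert-butyldimethylsilyl)oxy]-2,6,6-trimethylcyclohex-2-en-1-one; 8 ethyl acetate
Product: 11 ethyl 2-[(4S)-1-acetoxy-4-[(tert-butyldimethylsilyl)oxy]-2,6,6-trimethylcyclohex-2-en-1-yl]acetate (C1 epimers), via lithium enolate of ethyl acetate 9 (not isolated), via lithium aldolate of the ring B enone 10 (not isolated)
Conditions: 8, LiN(i-Pr)2, THF, −78 °C; then 7, −78 °C; then Ac2O, −78 → 0 °C
Reagents that add atoms: acetic anhydride, CC(=O)OC(C)=O
Why: Intermolecular aldol addition: the small lithium ester enolate adds 1,2 to the hindered enone carbonyl at −78 °C, and acetylating the tertiary aldolate in the flask prevents retro-aldol cleavage; the new carbinol centre is an irrelevant epimer mixture that is removed in step 7.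

Step 7
Reactants: 11 ethyl 2-[(4S)-1-acetoxy-4-[(tert-butyldimethylsilyl)oxy]-2,6,6-trimethylcyclohex-2-en-1-yl]acetate
Product: 12 ethyl (2E)-2-[(4S)-4-[(tert-butyldimethylsilyl)oxy]-2,6,6-trimethylcyclohex-2-en-1-ylidene]acetate
Conditions: DBU, toluene, rt; chromatographic separation of the alkene isomers
Reagents that add atoms: none
Why: E1cB elimination of acetate through the ester enolate (the only β-hydrogens are on the CH2CO2Et carbon) avoids an allylic cation next to the silyl ether; both alkene isomers form, the (E)-isomer (ester on the gem-dimethyl side) is isolated, and the (Z)-isomer is re-equilibrated with catalytic I2 under light and recycled.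

Step 8
Reactants: 12 ethyl (2E)-2-[(4S)-4-[(tert-butyldimethylsilyl)oxy]-2,6,6-trimethylcyclohex-2-en-1-ylidene]acetate
Product: 13 (2E)-2-[(4S)-4-[(tert-butyldimethylsilyl)oxy]-2,6,6-trimethylcyclohex-2-en-1-ylidene]ethan-1-ol
Conditions: i-Bu2AlH, CH2Cl2, −78 °C
Reagents that add atoms: none
Why: 1,2-reduction of the conjugated ester to the allylic alcohol by the aluminium hydride, without touching the diene or its geometry.

Step 9
Reactants: 13 (2E)-2-[(4S)-4-[(tert-butyldimethylsilyl)oxy]-2,6,6-trimethylcyclohex-2-en-1-ylidene]ethan-1-ol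
Product: 14 (2E)-2-[(4S)-4-[(tert-butyldimethylsilyl)oxy]-2,6,6-trimethylcyclohex-2-en-1-ylidene]acetaldehyde
Conditions: MnO2, CH2Cl2, rt
Reagents that add atoms: none
Why: Neutral, chemoselective allylic oxidation with MnO2, which keeps the exocyclic alkene geometry and the silyl ether.

Step 10
Reactants: 14 (2E)-2-[(4S)-4-[(tert-butyldimethylsilyl)oxy]-2,6,6-trimethylcyclohex-2-en-1-ylidene]acetaldehyde; 15 2-(triphenylphosphoranylidene)propanal
Product: 16 (2E,4E)-4-[(4S)-4-[(tert-butyldimethylsilyl)oxy]-2,6,6-trimethylcyclohex-2-en-1-ylidene]-2-methylbut-2-enal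
Conditions: toluene, 80 °C
Reagents that add atoms: none
Why: Wittig reaction with a stabilised formyl ylide gives the (E)-trisubstituted enal under neutral conditions; the more conjugated, α-branched product is less electrophilic, so over-homologation is minor.

**Ring A: C14 aldehyde**

Step 11
Reactants: 17 2,6-dimethylphenol
Product: 19 2,6,6-trimethylcyclohexa-2,4-dien-1-one, via lithium 2,6-dimethylphenoxide 18 (not isolated)
Conditions: n-BuLi, toluene, 0 °C; then MeI, 110 °C (sealed); Claisen alkali wash, distillation, use fresh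
Reagents that add atoms: iodomethane, CI
Why: Dearomatising ortho C-alkylation of a tight phenoxide ion pair in a non-polar solvent; the gem-dimethyl carbon blocks re-aromatisation, and the modest yield is acceptable from a very cheap phenol.

Step 12
Reactants: 19 2,6,6-trimethylcyclohexa-2,4-dien-1-one; 20 tert-butyl acetate
Product: 23 tert-butyl 2-(1-acetoxy-2,6,6-trimethylcyclohexa-2,4-dien-1-yl)acetate (racemic), via lithium enolate of tert-butyl acetate 21 (not isolated), via lithium aldolate of the ring A dienone 22 (not isolated)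
Conditions: 20 (1.5 equiv), LiN(i-Pr)2, THF, −78 °C; then 19, −78 °C; then Ac2O, −78 → 0 °C
Reagents that add atoms: acetic anhydride, CC(=O)OC(C)=O
Why: Intermolecular aldol addition of the same type as in step 6; the lithium enolate of tert-butyl acetate does not self-condense, so it can be used in excess to add 1,2 to the hindered, dimerisation-prone dienone quickly, and acetate trapping means the acid-labile dienyl carbinol is never isolated.

Step 13
Reactants: 23 tert-butyl 2-(1-acetoxy-2,6,6-trimethylcyclohexa-2,4-dien-1-yl)acetate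
Product: 24 tert-butyl (2Z)-2-(2,6,6-trimethylcyclohexa-2,4-dien-1-ylidene)acetate
Conditions: DBU, toluene, 0 °C → rt; chromatographic separation of the alkene isomers
Reagents that add atoms: none
Why: Base-mediated E1cB elimination gives the cross-conjugated trienoate without passing through the arenium-type cation that would undergo a methyl shift and aromatise; the (Z)-isomer (ester on the gem-dimethyl side) is isolated and the other isomer is recycled by I2/light equilibration.

Step 14
Reactants: 24 tert-butyl (2Z)-2-(2,6,6-trimethylcyclohexa-2,4-dien-1-ylidene)acetate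
Product: 25 (2Z)-2-(2,6,6-trimethylcyclohexa-2,4-dien-1-ylidene)ethan-1-ol
Conditions: i-Bu2AlH (3 equiv), CH2Cl2, −78 → 0 °C
Reagents that add atoms: none
Why: 1,2-reduction of the conjugated tert-butyl ester to the allylic alcohol with excess aluminium hydride, leaving the triene and its geometry intact.

Step 15
Reactants: 25 (2Z)-2-(2,6,6-trimethylcyclohexa-2,4-dien-1-ylidene)ethan-1-ol
Product: 26 (2Z)-2-(2,6,6-trimethylcyclohexa-2,4-dien-1-ylidene)acetaldehyde
Conditions: MnO2, CH2Cl2, 0 °C → rt
Reagents that add atoms: none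
Why: Mild neutral allylic oxidation with MnO2 that retains the alkene geometry.

Step 16
Reactants: 26 (2Z)-2-(2,6,6-trimethylcyclohexa-2,4-dien-1-ylidene)acetaldehyde; 15 2-(triphenylphosphoranylidene)propanal
Product: 27 (2E,4Z)-2-methyl-4-(2,6,6-trimethylcyclohexa-2,4-dien-1-ylidene)but-2-enal
Conditions: toluene, 70 °C, dilute
Reagents that add atoms: none
Why: (E)-selective Wittig reaction with the stabilised formyl ylide, as in step 10; the product has no enolisable hydrogen, which suits the later HWE step.

**Central C12 unit**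

Step 17
Reactants: 28 trans-1,4-dioxane-2,3-diol (anhydrous glyoxal equivalent); 29 ethyl (2E)-4-(diethoxyphosphoryl)-3-methylbut-2-enoate (triethyl 3-methyl-4-phosphonocrotonate)
Product: 33 diethyl (2E,4E,6E,8E)-3,8-dimethyldeca-2,4,6,8-tetraenedioate, via sodium phosphonate carbanion 30 (not isolated), via glyoxal 31 (not isolated), via ethyl (2E,4E)-3-methyl-6-oxohexa-2,4-dienoate 32 (not isolated)
Conditions: 29 (2.2 equiv), NaH, THF, 0 °C; then 28, 0 °C → rt; recrystallise
Reagents that add atoms: none
Why: Twofold HWE olefination: the bis-hemiacetal releases glyoxal under the basic conditions, the vinylogous phosphonate reacts at its α-carbon to give (E)-disubstituted alkenes, and the symmetrical all-E diester is purified by crystallisation.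

Step 18
Reactants: 33 diethyl (2E,4E,6E,8E)-3,8-dimethyldeca-2,4,6,8-tetraenedioate
Product: 34 (2E,4E,6E,8E)-3,8-dimethyldeca-2,4,6,8-tetraene-1,10-diol
Conditions: i-Bu2AlH, CH2Cl2/THF, −78 → −20 °C
Reagents that add atoms: none
Why: Clean 1,2-reduction of both conjugated esters to the bis-allylic diol.

Step 19
Reactants: 34 (2E,4E,6E,8E)-3,8-dimethyldeca-2,4,6,8-tetraene-1,10-diol
Product: 35 (2E,4E,6E,8E)-1,10-dibromo-3,8-dimethyldeca-2,4,6,8-tetraene
Conditions: PBr3, pyridine (cat.), Et2O, −20 °C; used crude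
Reagents that add atoms: phosphorus tribromide, BrP(Br)Br
Why: Conversion of the primary allylic alcohols into bromides through phosphite esters (SN2), which keeps the alkene geometry; the labile dibromide is used at once.

Step 20
Reactants: 35 (2E,4E,6E,8E)-1,10-dibromo-3,8-dimethyldeca-2,4,6,8-tetraene
Product: 36 tetraethyl [(2E,4E,6E,8E)-3,8-dimethyldeca-2,4,6,8-tetraene-1,10-diyl]bis(phosphonate)
Conditions: P(OEt)3, toluene, 100 °C
Reagents that add atoms: triethyl phosphite, CCOP(OCC)OCC
Why: Michaelis–Arbuzov reaction at the primary allylic carbons, the standard route to polyene bis-phosphonates.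

**Assembly**

Step 21
Reactants: 36 tetraethyl [(2E,4E,6E,8E)-3,8-dimethyldeca-2,4,6,8-tetraene-1,10-diyl]bis(phosphonate); 27 (2E,4Z)-2-methyl-4-(2,6,6-trimethylcyclohexa-2,4-dien-1-ylidene)but-2-enal
Product: 38 diethyl [(2E,4E,6E,8E,10E,12E,14Z)-3,8,12-trimethyl-14-(2,6,6-trimethylcyclohexa-2,4-dien-1-ylidene)tetradeca-2,4,6,8,10,12-hexaen-1-yl]phosphonate, via monosodium carbanion of the bis-phosphonate 37 (not isolated)
Conditions: 36 (3 equiv), NaN(SiMe3)2 (1 equiv on 27), THF, −78 °C; then 27, −78 → 0 °C, dark; excess 36 recovered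
Reagents that add atoms: none
Why: (E)-selective HWE olefination forming C10'=C11'; the excess of bis-phosphonate with only one equivalent of base enforces mono-olefination, and the polar mono-phosphonate is easily separated from the non-polar double adduct.

Step 22
Reactants: 38 diethyl [(2E,4E,6E,8E,10E,12E,14Z)-3,8,12-trimethyl-14-(2,6,6-trimethylcyclohexa-2,4-dien-1-ylidene)tetradeca-2,4,6,8,10,12-hexaen-1-yl]phosphonate; 16 (2E,4E)-4-[(4S)-4-[(tert-butyldimethylsilyl)oxy]-2,6,6-trimethylcyclohex-2-en-1-ylidene]-2-methylbut-2-enal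
Product: 40 (3S,6E,6'Z)-3-[(tert-butyldimethylsilyl)oxy]-2',3',4',5'-tetradehydro-4,5'-retro-β,β-carotene (silyl ether of the target), via sodium carbanion of the C26 phosphonate 39 (not isolated)
Conditions: 38 (1.2 equiv), NaN(SiMe3)2, THF, −78 °C; then 16, −78 → 0 °C, dark
Reagents that add atoms: none
Why: (E)-selective HWE olefination forming C10=C11; the pre-formed carbanion, without excess base, adds to the aldehyde at −78 °C faster than it can remove the vinylogously acidic C3–H, so the stereocentre and both ring–chain geometries are kept.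

Step 23
Reactants: 40 (3S,6E,6'Z)-3-[(tert-butyldimethylsilyl)oxy]-2',3',4',5'-tetradehydro-4,5'-retro-β,β-carotene
Product: 41 (3S,6E,6'Z)-2',3',4',5'-tetradehydro-4,5'-retro-β,β-caroten-3-ol (target CNP0202479.1)
Conditions: Bu4NF, THF, 0 °C → rt, dark, argon; chromatography on deactivated silica, crystallisation
Reagents that add atoms: none
Why: Fluoride-induced desilylation is basic and non-ionising, so the very acid-labile polyenylic allylic alcohol and the C3 (S) centre survive; no iodine equilibration is used at this stage because it would scramble the two ring–chain double bonds.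

**Compound list**

1 | 2,6,6-trimethylcyclohex-2-ene-1,4-dione (ketoisophorone) | CC1=CC(=O)CC(C)(C)C1=O | starting material
2 | (6R)-2,2,6-trimethylcyclohexane-1,4-dione | O=C1[C@H](C)CC(=O)CC1(C)C | intermediate
3 | (4R,6R)-4-hydroxy-2,2,6-trimethylcyclohexan-1-one | O=C1[C@H](C)C[C@@H](O)CC1(C)C | intermediate
4 | (4R,6R)-4-[(tert-butyldimethylsilyl)oxy]-2,2,6-trimethylcyclohexan-1-one | O=C1[C@H](C)C[C@@H](O[Si](C)(C)C(C)(C)C)CC1(C)C | intermediate
5 | lithium enolate of 4 | [Li]OC1=C(C)C[C@@H](O[Si](C)(C)C(C)(C)C)CC1(C)C | intermediate (not isolated)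
6 | tert-butyl(dimethyl){[(1R)-3,5,5-trimethyl-4-[(trimethylsilyl)oxy]cyclohex-3-en-1-yl]oxy}silane | C[Si](C)(C)OC1=C(C)C[C@@H](O[Si](C)(C)C(C)(C)C)CC1(C)C | intermediate
7 | (4S)-4-[(tert-butyldimethylsilyl)oxy]-2,6,6-trimethylcyclohex-2-en-1-one | O=C1C(C)=C[C@@H](O[Si](C)(C)C(C)(C)C)CC1(C)C | intermediate
8 | ethyl acetate | CCOC(C)=O | starting material
9 | lithium enolate of ethyl acetate | [Li]OC(=C)OCC | intermediate (not isolated)
10 | lithium aldolate of 7 (C1 epimers) | CCOC(=O)CC1(O[Li])C(C)=C[C@@H](O[Si](C)(C)C(C)(C)C)CC1(C)C | intermediate (not isolated)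
11 | ethyl 2-[(4S)-1-acetoxy-4-[(tert-butyldimethylsilyl)oxy]-2,6,6-trimethylcyclohex-2-en-1-yl]acetate (C1 epimers) | CCOC(=O)CC1(OC(C)=O)C(C)=C[C@@H](O[Si](C)(C)C(C)(C)C)CC1(C)C | intermediate
12 | ethyl (2E)-2-[(4S)-4-[(tert-butyldimethylsilyl)oxy]-2,6,6-trimethylcyclohex-2-en-1-ylidene]acetate | CCOC(=O)/C=C1/C(C)=C[C@@H](O[Si](C)(C)C(C)(C)C)CC1(C)C | intermediate
13 | (2E)-2-[(4S)-4-[(tert-butyldimethylsilyl)oxy]-2,6,6-trimethylcyclohex-2-en-1-ylidene]ethan-1-ol | OC/C=C1/C(C)=C[C@@H](O[Si](C)(C)C(C)(C)C)CC1(C)C | intermediate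
14 | (2E)-2-[(4S)-4-[(tert-butyldimethylsilyl)oxy]-2,6,6-trimethylcyclohex-2-en-1-ylidene]acetaldehyde | O=C/C=C1/C(C)=C[C@@H](O[Si](C)(C)C(C)(C)C)CC1(C)C | intermediate
15 | 2-(triphenylphosphoranylidene)propanal | CC(C=O)=P(c1ccccc1)(c1ccccc1)c1ccccc1 | starting material
16 | (2E,4E)-4-[(4S)-4-[(tert-butyldimethylsilyl)oxy]-2,6,6-trimethylcyclohex-2-en-1-ylidene]-2-methylbut-2-enal | O=C/C(C)=C/C=C1/C(C)=C[C@@H](O[Si](C)(C)C(C)(C)C)CC1(C)C | intermediate
17 | 2,6-dimethylphenol | Cc1cccc(C)c1O | starting material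
18 | lithium 2,6-dimethylphenoxide | Cc1cccc(C)c1O[Li] | intermediate (not isolated)
19 | 2,6,6-trimethylcyclohexa-2,4-dien-1-one | CC1=CC=CC(C)(C)C1=O | intermediate
20 | tert-butyl acetate | CC(=O)OC(C)(C)C | starting material
21 | lithium enolate of tert-butyl acetate | [Li]OC(=C)OC(C)(C)C | intermediate (not isolated)
22 | lithium aldolate of 19 (racemic) | CC(C)(C)OC(=O)CC1(O[Li])C(C)=CC=CC1(C)C | intermediate (not isolated)
23 | tert-butyl 2-(1-acetoxy-2,6,6-trimethylcyclohexa-2,4-dien-1-yl)acetate (racemic) | CC(C)(C)OC(=O)CC1(OC(C)=O)C(C)=CC=CC1(C)C | intermediate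
24 | tert-butyl (2Z)-2-(2,6,6-trimethylcyclohexa-2,4-dien-1-ylidene)acetate | CC(C)(C)OC(=O)/C=C1/C(C)=CC=CC1(C)C | intermediate
25 | (2Z)-2-(2,6,6-trimethylcyclohexa-2,4-dien-1-ylidene)ethan-1-ol | OC/C=C1/C(C)=CC=CC1(C)C | intermediate
26 | (2Z)-2-(2,6,6-trimethylcyclohexa-2,4-dien-1-ylidene)acetaldehyde | O=C/C=C1/C(C)=CC=CC1(C)C | intermediate
27 | (2E,4Z)-2-methyl-4-(2,6,6-trimethylcyclohexa-2,4-dien-1-ylidene)but-2-enal | O=C/C(C)=C/C=C1/C(C)=CC=CC1(C)C | intermediate
28 | trans-1,4-dioxane-2,3-diol (racemic; glyoxal equivalent) | OC1OCCOC1O | starting material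
29 | ethyl (2E)-4-(diethoxyphosphoryl)-3-methylbut-2-enoate | CCOC(=O)/C=C(\C)CP(=O)(OCC)OCC | starting material
30 | sodium carbanion of 29 | CCOC(=O)/C=C(\C)[CH-]P(=O)(OCC)OCC.[Na+] | intermediate (not isolated)
31 | glyoxal | O=CC=O | intermediate (not isolated)
32 | ethyl (2E,4E)-3-methyl-6-oxohexa-2,4-dienoate | CCOC(=O)/C=C(C)/C=C/C=O | intermediate (not isolated)
33 | diethyl (2E,4E,6E,8E)-3,8-dimethyldeca-2,4,6,8-tetraenedioate | CCOC(=O)/C=C(C)/C=C/C=C/C(C)=C/C(=O)OCC | intermediate
34 | (2E,4E,6E,8E)-3,8-dimethyldeca-2,4,6,8-tetraene-1,10-diol | OC/C=C(C)/C=C/C=C/C(C)=C/CO | intermediate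
35 | (2E,4E,6E,8E)-1,10-dibromo-3,8-dimethyldeca-2,4,6,8-tetraene | BrC/C=C(C)/C=C/C=C/C(C)=C/CBr | intermediate
36 | tetraethyl [(2E,4E,6E,8E)-3,8-dimethyldeca-2,4,6,8-tetraene-1,10-diyl]bis(phosphonate) | CCOP(=O)(OCC)C/C=C(C)/C=C/C=C/C(C)=C/CP(=O)(OCC)OCC | intermediate
37 | monosodium carbanion of 36 | CCOP(=O)(OCC)[CH-]/C=C(C)/C=C/C=C/C(C)=C/CP(=O)(OCC)OCC.[Na+] | intermediate (not isolated)
38 | diethyl [(2E,4E,6E,8E,10E,12E,14Z)-3,8,12-trimethyl-14-(2,6,6-trimethylcyclohexa-2,4-dien-1-ylidene)tetradeca-2,4,6,8,10,12-hexaen-1-yl]phosphonate | CCOP(=O)(OCC)C/C=C(C)/C=C/C=C/C(C)=C/C=C/C(C)=C/C=C1/C(C)=CC=CC1(C)C | intermediate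
39 | sodium carbanion of 38 | CCOP(=O)(OCC)[CH-]/C=C(C)/C=C/C=C/C(C)=C/C=C/C(C)=C/C=C1/C(C)=CC=CC1(C)C.[Na+] | intermediate (not isolated)
40 | (3S,6E,6'Z)-3-[(tert-butyldimethylsilyl)oxy]-2',3',4',5'-tetradehydro-4,5'-retro-β,β-carotene | CC1=CC=CC(C)(C)\C1=C/C=C(C)/C=C/C=C(C)/C=C/C=C/C(C)=C/C=C/C(C)=C/C=C1/C(C)=C[C@@H](O[Si](C)(C)C(C)(C)C)CC1(C)C | intermediate
41 | (3S,6E,6'Z)-2',3',4',5'-tetradehydro-4,5'-retro-β,β-caroten-3-ol (CNP0202479.1) | CC1=CC=CC(C)(C)\C1=C/C=C(C)/C=C/C=C(C)/C=C/C=C/C(C)=C/C=C/C(C)=C/C=C1/C(C)=C[C@@H](O)CC1(C)C | target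

**Step count**
Total: 23 steps. Longest linear sequence: 12 steps (steps 1–10, 22, 23).

**Three steps most likely to fail, with fallbacks**

Step 6 (enolate addition to the hindered enone 7; conjugate addition or γ-deprotonation may compete). The fallback sets out from 7 and returns at 14. Ethynylmagnesium bromide with CeCl3 in THF at −78 °C adds 1,2 to 7 and gives the tertiary propargylic alcohol (4S)-4-[(tert-butyldimethylsilyl)oxy]-1-ethynyl-2,6,6-trimethylcyclohex-2-en-1-ol F1. A Meyer–Schuster rearrangement of this carbinol with (Ph3SiO)3VO in toluene at 100 °C then gives aldehyde 14 directly as an E/Z mixture, from which the (E)-isomer is separated. Steps 6–9 are bypassed.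

Step 13 (elimination from the dienyl acetate 23; ionisation to an arenium-type cation with methyl shift and aromatisation can compete). The fallback sets out from 19 and returns at 24. A Peterson olefination is used: tert-butyl (trimethylsilyl)acetate is deprotonated with LiN(i-Pr)2 in THF at −78 °C to give the lithium enolate of tert-butyl (trimethylsilyl)acetate F2, which adds to 19 to give lithium 1-[2-tert-butoxy-2-oxo-1-(trimethylsilyl)ethyl]-2,6,6-trimethylcyclohexa-2,4-dien-1-olate F3; neither is isolated. On warming to 0 °C the adduct loses silanolate and gives ester 24 as an E/Z mixture that is separated as before. No ionisable tertiary ester is ever formed, and steps 12–13 are bypassed.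

Step 17 (double olefination of the glyoxal surrogate; Cannizzaro-type loss of glyoxal or a stalled mono-olefination). The fallback sets out from 29 and returns at 33. Carbanion 30 (NaH, THF) is first condensed with the monoprotected glyoxal 2,2-dimethoxyacetaldehyde to give ethyl (2E,4E)-6,6-dimethoxy-3-methylhexa-2,4-dienoate F4. Aqueous formic acid then unmasks the aldehyde, giving 32 as an isolated compound, and a second HWE reaction of 32 with 30 gives diester 33.

**Further compounds**
F1 | step 6 | (4S)-4-[(tert-butyldimethylsilyl)oxy]-1-ethynyl-2,6,6-trimethylcyclohex-2-en-1-ol | C#CC1(O)C(C)=C[C@@H](O[Si](C)(C)C(C)(C)C)CC1(C)C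
F2 | step 13 | lithium enolate of tert-butyl (trimethylsilyl)acetate | [Li]OC(=C[Si](C)(C)C)OC(C)(C)C
F3 | step 13 | lithium 1-[2-tert-butoxy-2-oxo-1-(trimethylsilyl)ethyl]-2,6,6-trimethylcyclohexa-2,4-dien-1-olate | CC(C)(C)OC(=O)C([Si](C)(C)C)C1(O[Li])C(C)=CC=CC1(C)C
F4 | step 17 | ethyl (2E,4E)-6,6-dimethoxy-3-methylhexa-2,4-dienoate | CCOC(=O)/C=C(C)/C=C/C(OC)OC
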